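In a one-step world a species with a single exit of rate constant k loses a factor e every 1/k, and the bench habit is to count such lifetimes against the run. Here is the flask:

substrate 0.087 M; other conformer 1.00 equiv (fed, over 8.0 min); time 8.0 d; the fed solution adds 1.0 times the starting volume

    substrate ⇌ other conformer (K1 = 0.206, k1 = 8.36 h⁻¹)
    substrate → target (k2 = 1.18 h⁻¹)
    other conformer → isomer of the product (k3 = 79.1 h⁻¹)
    target ⇌ isomer of the product (K4 = 0.79, k4 = 0.425 h⁻¹)
    substrate → decomposition product (k5 = 6.72 × 10⁻⁴ h⁻¹)
    target → over-reaction product (k6 = 0.639 h⁻¹)

- over-reaction product at 8.0 d, in percent of the substrate and other conformer together charged
- amount of target if the flask were left three thousand times as long, in percent of the substrate and other conformer together charged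

- charges are per starting volume, the dose included; the dosed solution carries all of it
- in a conversion other conformer counts as not yet reacted
- run time (flask): 8.0 d

The half-life of substrate by the path to target alone, 0.59 h, is short against 8.0 d, so we look for the slow stage further on, in the pool of target and isomer of the product. That pool empties by the target's exit to over-reaction product, with constant 0.639 h⁻¹.

The usual rule treats the pool as a pre-equilibrium. The symmetric case is the zero of the scale: at an equilibrium constant of one the pool sits evenly and drains at half the exit constant. With 0.79 the target's fraction of the pool is 55.9 %, which gives 0.357 h⁻¹.

But the rule needs exchange to outrun exit, and exit over the summed exchange constants is 0.664, which is not small. So we solve the pair exactly. The back constant is 0.538 h⁻¹, the roots sum to 1.60 h⁻¹, and their product is the exit constant times the back constant. The smaller root, 0.255 h⁻¹, is what we call the drain rate: the rate at which the pool's fraction of the charge finally falls. It is slower than the rule's figure. Over 8.0 d it counts 49.0 lifetimes, so we commit to over-reaction product holding nearly all of the charge and to target reading zero at the far longer time.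

The forecast says >99.9 % and 0 %, with the pool said to “drain irreversibly to over-reaction product with a slowest rate” of about 0.25 per hour.

The flask gives >99.9 % over-reaction product at 8.0 d and 0 % target at the far longer time. Of the turnover of the path from target to over-reaction product up to 8.0 d, 99.1 % lies behind it after 0.800 d. For that time the drain rate counts 4.90 lifetimes, which as an estimate, counted from the start and without the filling of the pool, is a factor of 0.748 %.

For the same flask read at 3.0 d, the drain rate counts 18.4 lifetimes, by the same estimate a factor of <0.001 %. The computed reading there is >99.9 % over-reaction product and 0 % target.

(The rate constants stand for no real mixture; the run is a simulation.)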